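## Retrosynthetic overview

1. The target is (2S,4R)-7,3',4'-trihydroxyflavan joined from C4 to C8' of (−)-epigallocatechin. The strategy rests on the chain C2–C3–C4 of ring C, which carries ring B on C2 and, on C4, both ring A (through C4a) and ring D (through C8').
2. Ring C is opened at O1–C2 (Mitsunobu closure with inversion, the only ring built) and C2 is traced back to an aryl ketone (Corey–Bakshi–Shibata reduction).
3. The ketone is cut at C2–C3 and C4–C4a, so C3–C4 becomes the vinyl group of 8-vinyl-hexa-O-benzyl-epigallocatechin. One nickel/photoredox step joins it with a ring B aroyl radical (from an arylglyoxylic acid) and a ring A aryl bromide, and a chiral bis(oxazoline) on nickel sets C4.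
4. Rings D, F and E come intact from (−)-epigallocatechin (benzylation, C8' bromination, vinylation). Ring A comes from 4-bromoresorcinol and ring B from 3,4-dibenzyloxyacetophenone.
5. Ring order: D, F, E are carried from the start, A and B arrive as arenes, ring C closes in step 11, and hydrogenolysis ends the route.

Key step: step 8

Remarks on the chemistry:
- Ring labels: the upper flavan unit has rings A (benzo), C (pyran) and B (catechol) with unprimed atoms. The lower epigallocatechin unit has rings D (benzo), F (pyran) and E (pyrogallol) with primed atoms.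
- Protecting groups: the lower unit is carried as its hexabenzyl ether (3'-O-benzyl included, six benzyl groups in all), so that no second alcohol is present at the Mitsunobu stage.
- Ring A ortho oxygen: it is a TBS ether, removed by fluoride only after the ketone has been reduced. A free ortho phenol would close onto the C2 ketone as a cyclic hemiketal, and acid strong enough to cleave an acetal would ionise the electron-rich C2 carbinol and endanger the acid-labile C4–C8' bond.
- Assumption: the sense of induction of the nickel bis(oxazoline) catalyst at C4 cannot be predicted with confidence for this substrate. The (S,S) ligand is written, and its antipode is used if the C4 epimer should predominate.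

## Route

Step 1
Reactants: 1 (−)-epigallocatechin
Product: 2 5,7,3',4',5'-penta-O-benzyl-(−)-epigallocatechin
Conditions: BnBr (5.5 equiv), K2CO3, degassed DMF, argon, 0 °C to rt
Reagents that add atoms: benzyl bromide, BrCc1ccccc1
Why: Williamson etherification in which K2CO3 ionises only the five phenols and not the secondary 3'-OH, while low temperature and exclusion of air should hold back pyrogallol oxidation, C-benzylation of ring D and base-induced epimerisation at C2', so both stereocentres are carried through unchanged.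

Step 2
Reactants: 2 5,7,3',4',5'-penta-O-benzyl-(−)-epigallocatechin
Product: 3 3,5,7,3',4',5'-hexa-O-benzyl-(−)-epigallocatechin
Conditions: NaH, BnBr, DMF, 0 °C to rt
Reagents that add atoms: benzyl bromide, BrCc1ccccc1
Why: Williamson etherification of the secondary alcohol through its sodium alkoxide; with every phenol capped no phenoxide can open ring F, so C2' and C3' keep their configuration.

Step 3
Reactants: 3 3,5,7,3',4',5'-hexa-O-benzyl-(−)-epigallocatechin
Product: 4 8-bromo-3,5,7,3',4',5'-hexa-O-benzyl-(−)-epigallocatechin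
Conditions: NBS (1.0 equiv), CH2Cl2, −78 °C to 0 °C
Reagents that add atoms: N-bromosuccinimide, O=C1CCC(=O)N1Br
Why: Electrophilic aromatic bromination of the phloroglucinol-type ring D, which in per-benzylated flavan-3-ols is known to react at C8' (ortho to O1' and 7'-OBn, para to 5'-OBn) in preference to C6' and to ring E, and one equivalent at low temperature should avoid the 6',8'-dibromide.

Step 4
Reactants: 4 8-bromo-3,5,7,3',4',5'-hexa-O-benzyl-(−)-epigallocatechin
Product: 5 8-vinyl-3,5,7,3',4',5'-hexa-O-benzyl-(−)-epigallocatechin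
Conditions: CH2=CHBF3K, Pd(dppf)Cl2·CH2Cl2 (5 mol%), Cs2CO3, THF/H2O 9:1, 80 °C
Reagents that add atoms: potassium vinyltrifluoroborate, [K+].C=C[B-](F)(F)F
Why: Suzuki–Miyaura vinylation with the trifluoroborate, a combination that tolerates di-ortho-substituted electron-rich aryl bromides, with the benzyl ethers and both stereocentres inert.

Step 5
Reactants: 6 4-bromoresorcinol
Product: 7 5-(benzyloxy)-2-bromophenol
Conditions: BnBr (1.0 equiv), K2CO3 (1.0 equiv), acetone, rt to 50 °C
Reagents that add atoms: benzyl bromide, BrCc1ccccc1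
Why: Williamson monobenzylation in which the hydroxyl para to bromine is unhindered and free of the OH···Br hydrogen bond, so it should react faster than the shielded hydroxyl ortho to bromine; the dibenzyl ether and the regioisomer are removed by chromatography.

Step 6
Reactants: 7 5-(benzyloxy)-2-bromophenol
Product: 8 [5-(benzyloxy)-2-bromophenoxy](tert-butyl)dimethylsilane
Conditions: TBSCl, imidazole, DMF, rt
Reagents that add atoms: tert-butyldimethylsilyl chloride, CC(C)(C)[Si](C)(C)Cl
Why: Standard silylation of the remaining phenol, giving a small ortho group that survives weak base, borane and nickel catalysis and is later removed by fluoride without acid.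

Step 7
Reactants: 9 1-[3,4-bis(benzyloxy)phenyl]ethanone
Product: 10 2-[3,4-bis(benzyloxy)phenyl]-2-oxoacetic acid
Conditions: SeO2, pyridine, 100 °C; then aq. HCl work-up
Reagents that add atoms: selenium dioxide, O=[Se]=O
Why: Riley-type selenium dioxide oxidation of an aryl methyl ketone in pyridine, the standard route to arylglyoxylic acids, under which aryl benzyl ethers are not attacked.

Step 8
Reactants: 5 8-vinyl-3,5,7,3',4',5'-hexa-O-benzyl-(−)-epigallocatechin (1.0 equiv); 8 [5-(benzyloxy)-2-bromophenoxy](tert-butyl)dimethylsilane (2.0 equiv); 10 2-[3,4-bis(benzyloxy)phenyl]-2-oxoacetic acid (2.5 equiv)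
Product: 11 (3R)-3-[4-(benzyloxy)-2-(tert-butyldimethylsilyloxy)phenyl]-1-[3,4-bis(benzyloxy)phenyl]-3-(3,5,7,3',4',5'-hexa-O-benzyl-epigallocatechin-8-yl)propan-1-one
Conditions: Ir[dF(CF3)ppy]2(dtbbpy)PF6 (2 mol%), NiBr2·glyme (10 mol%), (4S,4'S)-4,4'-diisopropyl-4,4',5,5'-tetrahydro-2,2'-bioxazole (12 mol%), K2HPO4 (3 equiv, stirred with 10 before 5 is added), degassed DMA, 450 nm LEDs, 10 °C
Reagents that add atoms: none
Why: Proposed new method: the photoexcited trivalent iridium complex should oxidise the carboxylate of 10, loss of CO2 gives the 3,4-dibenzyloxybenzoyl radical, this adds to the CH2 terminus of the vinyl group of 5 (forming C2–C3), the resulting C4 benzylic radical is captured by the arylnickel bromide formed from zerovalent nickel and 8, reductive elimination from trivalent nickel forms C4–C4a, and the reduced divalent iridium complex returns monovalent nickel to zerovalent nickel. The closest known reaction types are nickel/photoredox three-component acyl-arylation of alkenes and enantioselective nickel-catalysed 1,2-dicarbofunctionalisation of vinylarenes, which have not been combined with an alpha-keto acid, a 2,6-dioxygenated styrene and catalyst-controlled stereochemistry. No ring is closed. The new stereocentre C4 is to be set as (R) by the C2-symmetric bis(oxazoline) on nickel at the radical-capture and reductive-elimination stage, since the stereocentres of ring F are too remote to decide the face. The step needs terminal regioselectivity and three-component selectivity over direct acyl–aryl coupling: the unhindered CH2 terminus and the stabilisation of the C4 radical by the trioxygenated ring D secure the first, and the high radical affinity of the styrene together with the slow oxidative addition of the electron-rich ortho-substituted bromide (low standing arylnickel concentration) should favour the second. A carboxylate oxidised by electron transfer is the acyl source so that the nine O-benzyl CH2 groups never meet a hydrogen-atom-transfer catalyst, and 10 is neutralised before the acid-sensitive styrene 5 is added.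

Step 9
Reactants: 11 (3R)-3-[4-(benzyloxy)-2-(tert-butyldimethylsilyloxy)phenyl]-1-[3,4-bis(benzyloxy)phenyl]-3-(hexa-O-benzyl-epigallocatechin-8-yl)propan-1-one
Product: 12 (1R,3R)-3-[4-(benzyloxy)-2-(tert-butyldimethylsilyloxy)phenyl]-1-[3,4-bis(benzyloxy)phenyl]-3-(hexa-O-benzyl-epigallocatechin-8-yl)propan-1-ol
Conditions: (S)-1-methyl-3,3-diphenyl-tetrahydro-1H,3H-pyrrolo[1,2-c][1,3,2]oxazaborole (20 mol%), BH3·SMe2, THF/toluene, −20 °C; MeOH quench
Reagents that add atoms: none
Why: Corey–Bakshi–Shibata reduction in which borane held on the oxazaborolidine nitrogen delivers hydride to the ketone bound anti to its larger aryl group, so the (S)-catalyst should give the (R)-carbinol at the future C2 under catalyst control, independent of the C4 centre, with silyl and benzyl ethers inert.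

Step 10
Reactants: 12 (1R,3R)-3-[4-(benzyloxy)-2-(tert-butyldimethylsilyloxy)phenyl]-1-[3,4-bis(benzyloxy)phenyl]-3-(hexa-O-benzyl-epigallocatechin-8-yl)propan-1-ol
Product: 13 (1R,3R)-3-[4-(benzyloxy)-2-hydroxyphenyl]-1-[3,4-bis(benzyloxy)phenyl]-3-(hexa-O-benzyl-epigallocatechin-8-yl)propan-1-ol
Conditions: Bu4NF, AcOH, THF, 0 °C
Reagents that add atoms: none
Why: Fluoride cleavage of the aryl silyl ether under acetic acid buffering, mild enough that the electron-rich benzylic carbinol, the C4–C8' bond and the benzyl ethers are left alone.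

Step 11
Reactants: 13 (1R,3R)-3-[4-(benzyloxy)-2-hydroxyphenyl]-1-[3,4-bis(benzyloxy)phenyl]-3-(hexa-O-benzyl-epigallocatechin-8-yl)propan-1-ol
Product: 14 (2S,4R)-7-(benzyloxy)-2-[3,4-bis(benzyloxy)phenyl]-4-(3,5,7,3',4',5'-hexa-O-benzyl-epigallocatechin-8-yl)chroman (nona-O-benzyl target)
Conditions: PPh3, DIAD (slow addition), toluene, 0.01 M, 0 °C to rt
Reagents that add atoms: none
Why: Mitsunobu etherification in which the C2 carbinol is activated as its alkoxyphosphonium ion and displaced by the ring A phenoxide in a 6-exo-tet SN2 closure, forming O1–C2 with inversion and turning the (R)-carbinol into the (2S) centre trans to the C4 aryl group; the phenol and the carbinol are the only free hydroxyl groups.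

Step 12
Reactants: 14 nona-O-benzyl target
Product: 15 (2S,4R)-7,3',4'-trihydroxyflavan-(4→8)-(−)-epigallocatechin (target, CNP0211965.1)
Conditions: H2 (1 atm), Pd(OH)2/C, degassed THF/MeOH 1:1, rt; filtration under argon
Reagents that add atoms: none
Why: Catalytic hydrogenolysis of the eight aryl benzyl ethers and the one alkyl benzyl ether, standard for benzylated proanthocyanidins, whose cyclic C2–O1 ethers and C4–C8' bond survive, and no stereocentre is touched.

## Compound list

1 | (−)-epigallocatechin | Oc1cc(O)c2c(c1)O[C@H](c1cc(O)c(O)c(O)c1)[C@H](O)C2 | starting material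
2 | 5,7,3',4',5'-penta-O-benzyl-(−)-epigallocatechin | c1c(OCc2ccccc2)cc(OCc2ccccc2)c2c1O[C@H](c1cc(OCc3ccccc3)c(OCc3ccccc3)c(OCc3ccccc3)c1)[C@H](O)C2 | intermediate
3 | 3,5,7,3',4',5'-hexa-O-benzyl-(−)-epigallocatechin | c1c(OCc2ccccc2)cc(OCc2ccccc2)c2c1O[C@H](c1cc(OCc3ccccc3)c(OCc3ccccc3)c(OCc3ccccc3)c1)[C@H](OCc1ccccc1)C2 | intermediate
4 | 8-bromo-3,5,7,3',4',5'-hexa-O-benzyl-(−)-epigallocatechin | Brc1c(OCc2ccccc2)cc(OCc2ccccc2)c2c1O[C@H](c1cc(OCc3ccccc3)c(OCc3ccccc3)c(OCc3ccccc3)c1)[C@H](OCc1ccccc1)C2 | intermediate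
5 | 8-vinyl-3,5,7,3',4',5'-hexa-O-benzyl-(−)-epigallocatechin | C=Cc1c(OCc2ccccc2)cc(OCc2ccccc2)c2c1O[C@H](c1cc(OCc3ccccc3)c(OCc3ccccc3)c(OCc3ccccc3)c1)[C@H](OCc1ccccc1)C2 | intermediate
6 | 4-bromoresorcinol | Oc1ccc(Br)c(O)c1 | starting material
7 | 5-(benzyloxy)-2-bromophenol | Oc1cc(OCc2ccccc2)ccc1Br | intermediate
8 | [5-(benzyloxy)-2-bromophenoxy](tert-butyl)dimethylsilane | CC(C)(C)[Si](C)(C)Oc1cc(OCc2ccccc2)ccc1Br | intermediate
9 | 1-[3,4-bis(benzyloxy)phenyl]ethanone | CC(=O)c1ccc(OCc2ccccc2)c(OCc2ccccc2)c1 | starting material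
10 | 2-[3,4-bis(benzyloxy)phenyl]-2-oxoacetic acid | OC(=O)C(=O)c1ccc(OCc2ccccc2)c(OCc2ccccc2)c1 | intermediate
11 | (3R)-3-[4-(benzyloxy)-2-(tert-butyldimethylsilyloxy)phenyl]-1-[3,4-bis(benzyloxy)phenyl]-3-(hexa-O-benzyl-epigallocatechin-8-yl)propan-1-one | O=C(C[C@H](c1ccc(OCc2ccccc2)cc1O[Si](C)(C)C(C)(C)C)c1c(OCc2ccccc2)cc(OCc2ccccc2)c2c1O[C@H](c1cc(OCc3ccccc3)c(OCc3ccccc3)c(OCc3ccccc3)c1)[C@H](OCc1ccccc1)C2)c1ccc(OCc2ccccc2)c(OCc2ccccc2)c1 | intermediate
12 | (1R,3R)-3-[4-(benzyloxy)-2-(tert-butyldimethylsilyloxy)phenyl]-1-[3,4-bis(benzyloxy)phenyl]-3-(hexa-O-benzyl-epigallocatechin-8-yl)propan-1-ol | O[C@H](C[C@H](c1ccc(OCc2ccccc2)cc1O[Si](C)(C)C(C)(C)C)c1c(OCc2ccccc2)cc(OCc2ccccc2)c2c1O[C@H](c1cc(OCc3ccccc3)c(OCc3ccccc3)c(OCc3ccccc3)c1)[C@H](OCc1ccccc1)C2)c1ccc(OCc2ccccc2)c(OCc2ccccc2)c1 | intermediate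
13 | (1R,3R)-3-[4-(benzyloxy)-2-hydroxyphenyl]-1-[3,4-bis(benzyloxy)phenyl]-3-(hexa-O-benzyl-epigallocatechin-8-yl)propan-1-ol | O[C@H](C[C@H](c1ccc(OCc2ccccc2)cc1O)c1c(OCc2ccccc2)cc(OCc2ccccc2)c2c1O[C@H](c1cc(OCc3ccccc3)c(OCc3ccccc3)c(OCc3ccccc3)c1)[C@H](OCc1ccccc1)C2)c1ccc(OCc2ccccc2)c(OCc2ccccc2)c1 | intermediate
14 | (2S,4R)-7-(benzyloxy)-2-[3,4-bis(benzyloxy)phenyl]-4-(hexa-O-benzyl-epigallocatechin-8-yl)chroman | C(c1ccccc1)Oc1ccc2c(c1)O[C@H](c1ccc(OCc3ccccc3)c(OCc3ccccc3)c1)C[C@H]2c1c(OCc3ccccc3)cc(OCc3ccccc3)c2c1O[C@H](c1cc(OCc3ccccc3)c(OCc3ccccc3)c(OCc3ccccc3)c1)[C@H](OCc1ccccc1)C2 | intermediate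
15 | (2S,4R)-7,3',4'-trihydroxyflavan-(4→8)-(−)-epigallocatechin | Oc1ccc2c(c1)O[C@H](c1ccc(O)c(O)c1)C[C@H]2c1c(O)cc(O)c2c1O[C@H](c1cc(O)c(O)c(O)c1)[C@H](O)C2 | target

## Step count and risks

Total step count: 12. Longest linear sequence: 9 steps (steps 1–4 and 8–12).

**Step 8 (three-component acyl-arylation).** The aroyl radical may couple directly with the arylnickel species before it adds to the alkene. The electron-rich C4 radical may be oxidised to a cation and trapped by carboxylate or water. Reductive elimination at a carbon flanked by three ortho oxygen substituents may be slow. Facial selectivity at nickel may be poor.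

The fallback sets out from 4 (using 8 and 9) and returns at 11. Bromine–lithium exchange on 4 (n-BuLi, THF, −78 °C) and a DMF quench should give 8-formyl-3,5,7,3',4',5'-hexa-O-benzyl-(−)-epigallocatechin F1. Claisen–Schmidt condensation of this with 9 (KOH, EtOH/THF) should give the chalcone (E)-1-[3,4-bis(benzyloxy)phenyl]-3-(hexa-O-benzyl-epigallocatechin-8-yl)prop-2-en-1-one F2. Miyaura borylation of 8 (B2pin2, Pd(dppf)Cl2, KOAc, dioxane, 80 °C) should give 2-[4-(benzyloxy)-2-(tert-butyldimethylsilyloxy)phenyl]-4,4,5,5-tetramethyl-1,3,2-dioxaborolane F3. Rhodium-catalysed asymmetric 1,4-addition of F3 to F2 (Hayashi–Miyaura; [Rh(OH)(cod)]2, BINAP of the antipode that gives the (R) centre, dioxane/H2O, no added base) then forms C4–C4a and sets C4 by the ligand. Any phenol set free is re-silylated (TBSCl, imidazole), and the sequence arrives at 11.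

**Step 11 (Mitsunobu closure).** The alkoxyphosphonium ion at the electron-rich benzylic C2 may ionise before it is displaced. This would erode the inversion (giving the 2,4-cis epimer) or lead to elimination toward the styrene.

The fallback sets out from 11 and returns at 14, closing ring C at O1–C8a with retention at C2. Reduction of 11 with the (R)-antipode of the oxazaborolidine and BH3·SMe2 should give (1S,3R)-3-[4-(benzyloxy)-2-(tert-butyldimethylsilyloxy)phenyl]-1-[3,4-bis(benzyloxy)phenyl]-3-(hexa-O-benzyl-epigallocatechin-8-yl)propan-1-ol F4. Desilylation (Bu4NF, AcOH) should give (1S,3R)-3-[4-(benzyloxy)-2-hydroxyphenyl]-1-[3,4-bis(benzyloxy)phenyl]-3-(hexa-O-benzyl-epigallocatechin-8-yl)propan-1-ol F5. Phenol-selective triflation (PhNTf2, Et3N, CH2Cl2) should give 5-(benzyloxy)-2-[(1R,3S)-3-[3,4-bis(benzyloxy)phenyl]-1-(hexa-O-benzyl-epigallocatechin-8-yl)-3-hydroxypropyl]phenyl trifluoromethanesulfonate F6. Palladium-catalysed intramolecular aryl etherification of the secondary alcohol (Pd2(dba)3, 2-di-tert-butylphosphino-2',4',6'-triisopropylbiphenyl, Cs2CO3, toluene, 80 °C) does not break the C2–O bond and should deliver 14.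

**Step 1 (direct benzylation of the free polyphenol).** The pyrogallol ring may oxidise under base, ring D may be C-benzylated, and phenoxide-driven opening of ring F may epimerise C2'.

The fallback sets out from 1 and returns at 3. Peracetylation (Ac2O, pyridine) should give the air-stable (−)-epigallocatechin hexaacetate F7. Acetate-to-benzyl exchange in one flask (BnBr, NaH, DMF, a measured amount of water, 0 °C) releases each oxygen anion only as fast as it is benzylated and should give 3 directly.

## Further compounds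

F1 | step 8 | 8-formyl-3,5,7,3',4',5'-hexa-O-benzyl-(−)-epigallocatechin | O=Cc1c(OCc2ccccc2)cc(OCc2ccccc2)c2c1O[C@H](c1cc(OCc3ccccc3)c(OCc3ccccc3)c(OCc3ccccc3)c1)[C@H](OCc1ccccc1)C2
F2 | step 8 | (E)-1-[3,4-bis(benzyloxy)phenyl]-3-(hexa-O-benzyl-epigallocatechin-8-yl)prop-2-en-1-one | O=C(/C=C/c1c(OCc2ccccc2)cc(OCc2ccccc2)c2c1O[C@H](c1cc(OCc3ccccc3)c(OCc3ccccc3)c(OCc3ccccc3)c1)[C@H](OCc1ccccc1)C2)c1ccc(OCc2ccccc2)c(OCc2ccccc2)c1
F3 | step 8 | 2-[4-(benzyloxy)-2-(tert-butyldimethylsilyloxy)phenyl]-4,4,5,5-tetramethyl-1,3,2-dioxaborolane | CC(C)(C)[Si](C)(C)Oc1cc(OCc2ccccc2)ccc1B1OC(C)(C)C(C)(C)O1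
F4 | step 11 | (1S,3R)-3-[4-(benzyloxy)-2-(tert-butyldimethylsilyloxy)phenyl]-1-[3,4-bis(benzyloxy)phenyl]-3-(hexa-O-benzyl-epigallocatechin-8-yl)propan-1-ol | O[C@@H](C[C@H](c1ccc(OCc2ccccc2)cc1O[Si](C)(C)C(C)(C)C)c1c(OCc2ccccc2)cc(OCc2ccccc2)c2c1O[C@H](c1cc(OCc3ccccc3)c(OCc3ccccc3)c(OCc3ccccc3)c1)[C@H](OCc1ccccc1)C2)c1ccc(OCc2ccccc2)c(OCc2ccccc2)c1
F5 | step 11 | (1S,3R)-3-[4-(benzyloxy)-2-hydroxyphenyl]-1-[3,4-bis(benzyloxy)phenyl]-3-(hexa-O-benzyl-epigallocatechin-8-yl)propan-1-ol | O[C@@H](C[C@H](c1ccc(OCc2ccccc2)cc1O)c1c(OCc2ccccc2)cc(OCc2ccccc2)c2c1O[C@H](c1cc(OCc3ccccc3)c(OCc3ccccc3)c(OCc3ccccc3)c1)[C@H](OCc1ccccc1)C2)c1ccc(OCc2ccccc2)c(OCc2ccccc2)c1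
F6 | step 11 | 5-(benzyloxy)-2-[(1R,3S)-3-[3,4-bis(benzyloxy)phenyl]-1-(hexa-O-benzyl-epigallocatechin-8-yl)-3-hydroxypropyl]phenyl trifluoromethanesulfonate | O[C@@H](C[C@H](c1ccc(OCc2ccccc2)cc1OS(=O)(=O)C(F)(F)F)c1c(OCc2ccccc2)cc(OCc2ccccc2)c2c1O[C@H](c1cc(OCc3ccccc3)c(OCc3ccccc3)c(OCc3ccccc3)c1)[C@H](OCc1ccccc1)C2)c1ccc(OCc2ccccc2)c(OCc2ccccc2)c1
F7 | step 1 | (−)-epigallocatechin hexaacetate | CC(=O)Oc1cc(OC(C)=O)c2c(c1)O[C@H](c1cc(OC(C)=O)c(OC(C)=O)c(OC(C)=O)c1)[C@H](OC(C)=O)C2
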